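**Retrosynthetic overview**
1. Target 14 ⇐ singlet-oxygen ene reaction on the 7(11)-en-8-one 13, which places the 11-OOH and the 6,7-alkene; the angelate is put on O3 while O1 is still silylated.
2. Eremophilane core 9 ⇐ eudesmane 3β,4β-epoxide carrying a C8 silyl enol ether (7): one cationic cascade (epoxide opening, 1,2-H shift C5→C4, 1,2-CH3 shift C10→C5, enone formation) sets C3, C4 and C5.
3. Eudesmane 3 ⇐ (1R,10R)-1,10-epoxygermacrone 2 by transannular cation–olefin cyclization (C5–C10 bond), which sets C1, C10 and C5.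
4. Epoxide 2 ⇐ germacrone 1 by catalytic asymmetric epoxidation, the only source of absolute configuration.
5. Ring order: the ten-membered ring is bought with germacrone; rings A and B (the decalin) close together in step 2; no ring is formed afterwards.

Assumption: eremophilane numbering is used; the target is the (1R,3S,4R,5R) compound, i.e. 3β-angeloyloxy-1β-hydroxy-11-hydroperoxyeremophila-6,9-dien-8-one with 4β,5β-methyls, and germacrone (bulk natural isolate) and angelic acid are taken as commercial starting materials.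

**Step 1**
Reactants: 1 germacrone
Product: 2 (1R,10R)-1,10-epoxygermacra-4E,7(11)-dien-8-one
Conditions: D-fructose-derived Shi ketone (30 mol%), KHSO5 (as 2KHSO5·KHSO4·K2SO4, 1.0 equiv), K2CO3, Bu4NHSO4, MeCN/CH2(OMe)2/aq. Na2B4O7 buffer (pH 10.5), 0 °C
Reagents that add atoms: potassium peroxymonosulfate (KHSO5), [K+].[O-]S(=O)(=O)OO
Why: Shi asymmetric epoxidation, in which the chiral dioxirane attacks the exposed outer face of the E-1(10)-alkene through a spiro transition state, selecting one of the rapidly interconverting planar-chiral ring conformers to give the (1R,10R)-trans-epoxide, while the 1(10)-alkene is expected to be the more reactive of the two trisubstituted alkenes toward electrophilic oxygen (the 4,5-epoxide is a separable minor regioisomer) and the electron-poor enone alkene is inert.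

**Step 2**
Reactants: 2 (1R,10R)-1,10-epoxygermacra-4E,7(11)-dien-8-one
Product: 4 (1R,5S,10R)-1-(tert-butyldimethylsilyloxy)eudesma-3,7(11)-dien-8-one, via eudesmadienol 3 (not isolated)
Conditions: BF3·OEt2 (20 mol%), CH2Cl2, −78 °C; then 2,6-lutidine, tBuMe2SiOTf, −78 → 0 °C
Reagents that add atoms: tert-butyldimethylsilyl triflate, CC(C)(C)[Si](C)(C)OS(=O)(=O)C(F)(F)F
Why: Lewis-acid-promoted transannular cation–olefin cyclization (the germacrene-to-eudesmane ring closure of the biosynthesis), in which the epoxide opens at tertiary C10 with inversion by the 4,5-alkene through the chair–chair conformer of the E,E-cyclodecadiene to form the C5–C10 bond and a trans-decalin with 1β-O (C1 untouched), 10β-CH3 and 5α-H, the C4 cation then losing H3 to give the Δ3 alkene (Δ4(15) and Δ4 isomers are by-products) before in situ silylation caps O1.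

**Step 3**
Reactants: 4 (1R,5S,10R)-1-(tert-butyldimethylsilyloxy)eudesma-3,7(11)-dien-8-one
Product: 6 3β,4β-epoxy-1β-(tert-butyldimethylsilyloxy)-5α-eudesm-7(11)-en-8-one, via bromohydrin 5 (not isolated)
Conditions: NBS, NaHCO3, acetone/H2O (5:1), 0 °C; then K2CO3, MeOH, 23 °C
Reagents that add atoms: water, O
Why: Halohydrin formation followed by intramolecular Williamson ring closure, in which Br+ adds to the Δ3 alkene from the α face (the β face is screened by the axial 10β-methyl), water opens the bromonium ion anti from the β face, and base closes either trans-bromohydrin to the same 3β,4β-epoxide, so the C3 oxygen ends up β, on the face a peracid would not reach, while the enone alkene is too electron-poor to react.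

**Step 4**
Reactants: 6 3β,4β-epoxy-1β-(tert-butyldimethylsilyloxy)-5α-eudesm-7(11)-en-8-one
Product: 9 (1R,3S,4R,5R)-1-(tert-butyldimethylsilyloxy)-3-hydroxyeremophila-7(11),9-dien-8-one, via silyl enol ether 7 (not isolated), via trimethylsilyl ether 8 (not isolated)
Conditions: LiN(iPr)2, Me3SiCl, THF, −78 °C, then concentrate and filter in pentane; Me3SiOTf (10 mol%), 2,6-di-tert-butylpyridine (20 mol%), CH2Cl2, −78 → −40 °C; then PPTS, MeOH, 0 °C
Reagents that add atoms: none
Why: Proposed new method: silylation of the epoxide oxygen by Me3Si+ triggers C4–O heterolysis in a trans-decalin where C4–O(β), C5–H(α) and C10–CH3(β) are mutually antiperiplanar, so H5 shifts to C4 (giving 4α-H and 4β-CH3 with the 3β-oxygen untouched), the axial C10 methyl shifts to C5 (5β-CH3), and the kinetically formed C8 silyl enol ether donates into C10 to end the sequence as a 2-silyloxyallyl cation that passes Me3Si+ to the next epoxide (net isomerization of 7 to 8 with the C9=C10 enone formed), after which mild methanolysis frees only the C3 hydroxyl; the closest known reactions are Lewis-acid backbone rearrangements of triterpene 3,4-epoxides, the Westphalen C10-to-C5 methyl shift of steroids and semipinacol rearrangements of epoxy silyl ethers, and the shifts mirror the eudesmyl-to-eremophilyl cation steps of the biosynthesis.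

**Step 5**
Reactants: 9 (1R,3S,4R,5R)-1-(tert-butyldimethylsilyloxy)-3-hydroxyeremophila-7(11),9-dien-8-one; 10 angelic acid
Product: 12 (1R,3S,4R,5R)-3-angeloyloxy-1-(tert-butyldimethylsilyloxy)eremophila-7(11),9-dien-8-one, via mixed anhydride 11 (not isolated)
Conditions: 10, 2,4,6-Cl3C6H2COCl, Et3N, toluene, 23 °C; then 9, 80 °C (no DMAP)
Reagents that add atoms: angelic acid (10), C/C=C(/C)C(=O)O
Why: Yamaguchi esterification through the mixed anhydride without a nucleophilic catalyst acylates the only free hydroxyl (the 3β-OH, equatorial in the preferred ring A conformer) and avoids Z-to-E isomerization of the angelate to the tiglate, with no stereocentre touched.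

**Step 6**
Reactants: 12 (1R,3S,4R,5R)-3-angeloyloxy-1-(tert-butyldimethylsilyloxy)eremophila-7(11),9-dien-8-one
Product: 13 (1R,3S,4R,5R)-3-angeloyloxy-1-hydroxyeremophila-7(11),9-dien-8-one
Conditions: HF·pyridine, pyridine/THF, 0 → 23 °C
Reagents that add atoms: none
Why: Fluoride-driven desilylation cleaves the Si–O bond to release the allylic 1β-hydroxyl under conditions that leave the angelate, the cross-conjugated dienone and all stereocentres intact.

**Step 7**
Reactants: 13 (1R,3S,4R,5R)-3-angeloyloxy-1-hydroxyeremophila-7(11),9-dien-8-one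
Product: 14 (1R,3S,4R,5R)-3-angeloyloxy-1-hydroxy-11-hydroperoxyeremophila-6,9-dien-8-one
Conditions: O2, meso-tetraphenylporphyrin (1 mol%), visible light, CH2Cl2, −20 °C, stopped at full conversion of 13
Reagents that add atoms: dioxygen, O=O
Why: Schenck ene reaction of singlet oxygen with the s-cis 7(11)-en-8-one, in which oxygen adds at C11 and hydrogen is taken from C6 (the alkyl group geminal to the carbonyl, the usual regioselectivity for α,β-unsaturated ketones) to give the tertiary 11-hydroperoxide and the new 6,7-alkene with no new stereocentre, while the C9=C10 enone (no alkyl group on its α-carbon) and the less reactive angelate are left alone.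

**Compound list**
1 | germacrone, (3E,7E)-3,7-dimethyl-10-(propan-2-ylidene)cyclodeca-3,7-dien-1-one | C/C1=C\CC/C(C)=C/CC(=C(C)C)C(=O)C1 | starting material
2 | (1R,10R)-1,10-epoxygermacra-4E,7(11)-dien-8-one (trans-epoxide) | C[C@]12O[C@@H]1CC/C(C)=C/CC(=C(C)C)C(=O)C2 | intermediate
3 | (1R,5S,10R)-1-hydroxyeudesma-3,7(11)-dien-8-one (1β-OH, 5α-H, 10β-CH3, trans-decalin) | C[C@@]12CC(=O)C(=C(C)C)C[C@H]1C(C)=CC[C@H]2O | intermediate
4 | (1R,5S,10R)-1-(tert-butyldimethylsilyloxy)eudesma-3,7(11)-dien-8-one | C[C@@]12CC(=O)C(=C(C)C)C[C@H]1C(C)=CC[C@H]2O[Si](C)(C)C(C)(C)C | intermediate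
5 | 3α-bromo-4β-hydroxy-1β-(tert-butyldimethylsilyloxy)-5α-eudesm-7(11)-en-8-one (4α-CH3, 10β-CH3) | C[C@@]12CC(=O)C(=C(C)C)C[C@H]1[C@@](C)(O)[C@H](Br)C[C@H]2O[Si](C)(C)C(C)(C)C | intermediate
6 | 3β,4β-epoxy-1β-(tert-butyldimethylsilyloxy)-5α-eudesm-7(11)-en-8-one (4α-CH3, 10β-CH3) | C[C@@]12CC(=O)C(=C(C)C)C[C@H]1[C@@]3(C)O[C@H]3C[C@H]2O[Si](C)(C)C(C)(C)C | intermediate
7 | 3β,4β-epoxy-1β-(tert-butyldimethylsilyloxy)-8-(trimethylsilyloxy)-5α-eudesma-7(11),8-diene (C8 silyl enol ether of 6) | C[C@@]12C=C(O[Si](C)(C)C)C(=C(C)C)C[C@H]1[C@@]3(C)O[C@H]3C[C@H]2O[Si](C)(C)C(C)(C)C | intermediate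
8 | (1R,3S,4R,5R)-1-(tert-butyldimethylsilyloxy)-3-(trimethylsilyloxy)eremophila-7(11),9-dien-8-one (1β-O, 3β-O, 4β-CH3, 5β-CH3) | C[Si](C)(C)O[C@H]1C[C@@H](O[Si](C)(C)C(C)(C)C)C2=CC(=O)C(=C(C)C)C[C@]2(C)[C@H]1C | intermediate
9 | (1R,3S,4R,5R)-1-(tert-butyldimethylsilyloxy)-3-hydroxyeremophila-7(11),9-dien-8-one | O[C@H]1C[C@@H](O[Si](C)(C)C(C)(C)C)C2=CC(=O)C(=C(C)C)C[C@]2(C)[C@H]1C | intermediate
10 | angelic acid, (Z)-2-methylbut-2-enoic acid | C/C=C(/C)C(=O)O | starting material
11 | (Z)-2-methylbut-2-enoic 2,4,6-trichlorobenzoic anhydride | C/C=C(/C)C(=O)OC(=O)c1c(Cl)cc(Cl)cc1Cl | intermediate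
12 | (1R,3S,4R,5R)-3-angeloyloxy-1-(tert-butyldimethylsilyloxy)eremophila-7(11),9-dien-8-one | C/C=C(/C)C(=O)O[C@H]1C[C@@H](O[Si](C)(C)C(C)(C)C)C2=CC(=O)C(=C(C)C)C[C@]2(C)[C@H]1C | intermediate
13 | (1R,3S,4R,5R)-3-angeloyloxy-1-hydroxyeremophila-7(11),9-dien-8-one | C/C=C(/C)C(=O)O[C@H]1C[C@@H](O)C2=CC(=O)C(=C(C)C)C[C@]2(C)[C@H]1C | intermediate
14 | (1R,3S,4R,5R)-3-angeloyloxy-1-hydroxy-11-hydroperoxyeremophila-6,9-dien-8-one (3β-angeloyloxy, 1β-OH, 4β,5β-dimethyl) | C/C=C(/C)C(=O)O[C@H]1C[C@@H](O)C2=CC(=O)C(C(C)(C)OO)=C[C@]2(C)[C@H]1C | target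

**Totals**
Total step count: 7. Longest linear sequence: 7 steps (1 → 14); angelic acid 10 is bought and enters in step 5.

**Steps most likely to fail, with fallbacks**

Step 4 (the rearrangement cascade) is the most uncertain. It can leak to the 3-ketone by hydride shift from C3, to eudesmenes by proton loss from the C4 or C5 cation, or to a cyclopropyl ketone by attack of the enol ether carbon C9 on C5. The fallback sets out from 6 and drops the silyl enol ether in favour of a proton-triggered, Westphalen-type rearrangement of a pre-esterified alkene. Et2AlN(C9H18) (diethylaluminium 2,2,6,6-tetramethylpiperidide, toluene, 0 °C) isomerizes the epoxide to the exocyclic allylic alcohol 1β-(tert-butyldimethylsilyloxy)-3β-hydroxy-5α-eudesma-4(15),7(11)-dien-8-one F1, keeping the 3β-oxygen. This unhindered equatorial alcohol is esterified under the step 5 conditions to its angelate, 3β-angeloyloxy-1β-(tert-butyldimethylsilyloxy)-5α-eudesma-4(15),7(11)-dien-8-one F2. Tf2NH (10 mol%) in (CF3)2CHOH/CH2Cl2 at 0 °C then protonates the exocyclic alkene to the same C4 cation. The neighbouring acyloxy group pushes the charge onward through the H5 and C10-methyl shifts, and loss of H9 gives the enone. The fallback comes back to the route at 12.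

Step 1 (asymmetric epoxidation) may give poor regioselectivity between the 1(10)- and 4,5-alkenes or low enantioselectivity on this flexible ring, and the epoxy ketone is base-sensitive. The fallback sets out from 1 and replaces catalyst control by resolution. mCPBA (CH2Cl2, 0 °C) gives racemic trans-1,10-epoxygermacra-4E,7(11)-dien-8-one F3 after removal of the 4,5-epoxide. BF3·OEt2 cyclizes it to racemic 1β-hydroxyeudesma-3,7(11)-dien-8-one F4. Esterification with (R)-O-methylmandelic acid (DCC, DMAP, CH2Cl2) and chromatographic separation of the two diastereomers gives the (R)-O-methylmandelate of the (1R,5S,10R)-alcohol F5. K2CO3/MeOH releases the alcohol, so the fallback comes back to the route at 3, which is silylated as in the second half of step 2.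

Step 2 (regiochemistry of cation termination) may give too little of the Δ3 isomer against the Δ4(15) and Δ4 isomers. The fallback sets out from 2 and changes the ring closure from cationic to radical. Cp2TiCl (trivalent titanium, made from Cp2TiCl2 and Mn dust, THF, 23 °C) opens the epoxide homolytically at C10; transannular radical cyclization and loss of a β-hydrogen from the C4 organotitanium give only the exocyclic alkene (1R,5S,10R)-1-hydroxyeudesma-4(15),7(11)-dien-8-one F6. RhCl3·3H2O (5 mol%, EtOH, 80 °C) then moves the double bond into ring A, and the fallback comes back to the route at 3.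

**Further compounds**
F1 | step 4 | 1β-(tert-butyldimethylsilyloxy)-3β-hydroxy-5α-eudesma-4(15),7(11)-dien-8-one | C[C@@]12CC(=O)C(=C(C)C)C[C@H]1C(=C)[C@@H](O)C[C@H]2O[Si](C)(C)C(C)(C)C
F2 | step 4 | 3β-angeloyloxy-1β-(tert-butyldimethylsilyloxy)-5α-eudesma-4(15),7(11)-dien-8-one | C[C@@]12CC(=O)C(=C(C)C)C[C@H]1C(=C)[C@@H](OC(=O)/C(C)=C\C)C[C@H]2O[Si](C)(C)C(C)(C)C
F3 | step 1 | racemic trans-1,10-epoxygermacra-4E,7(11)-dien-8-one (both enantiomers) | C[C@]12O[C@@H]1CC/C(C)=C/CC(=C(C)C)C(=O)C2.C[C@@]12O[C@H]1CC/C(C)=C/CC(=C(C)C)C(=O)C2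
F4 | step 1 | racemic 1β-hydroxyeudesma-3,7(11)-dien-8-one (both enantiomers) | C[C@@]12CC(=O)C(=C(C)C)C[C@H]1C(C)=CC[C@H]2O.C[C@]12CC(=O)C(=C(C)C)C[C@@H]1C(C)=CC[C@@H]2O
F5 | step 1 | (R)-O-methylmandelate of (1R,5S,10R)-1-hydroxyeudesma-3,7(11)-dien-8-one | C[C@@]12CC(=O)C(=C(C)C)C[C@H]1C(C)=CC[C@H]2OC(=O)[C@H](OC)c1ccccc1
F6 | step 2 | (1R,5S,10R)-1-hydroxyeudesma-4(15),7(11)-dien-8-one | C[C@@]12CC(=O)C(=C(C)C)C[C@H]1C(=C)CC[C@H]2O
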